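**Plan**

1. Numbering used below: tetralin C1 (pendant aryl), C2 (CH2OSO3H arm), C3 (CH2OH arm), C4 (ring CH2); benzo ring A = C4a–C8a with OMe on C6 and OH on C7; ring B is the saturated ring.
2. Last cut: the aryl–CH2 bond C4–C4a of ring B together with the S–O bond at the C4 oxygen. This leads back to a seven-membered cyclic sulfate (1,3,2-dioxathiepane 2,2-dioxide) spanning the oxygen of the C2 arm and an oxygen on C4.
3. What allows it: C4a stands para to the C7 phenol oxygen, so the phenoxide of ring A is a carbon nucleophile exactly there. The sulfated oxygen stands 1,4 to C4 (O–CH2–C2–C3–C4), so the leaving group on C4 and the sulfate half-ester of the target can be one and the same SO4 unit.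
4. Earlier cuts: C1–pendant aryl (conjugate addition to an (E)-arylidene lactone), C1=C2 (aldol condensation of a 4-substituted butyrolactone with silylated isovanillin), and the lactone back to an Evans alkylation.
5. Forward: lactone (C3) → arylidene lactone → cis diaryl lactone (C1, C2) → 1,4-diol → cyclic sulfate → ring B closed last by the unmasked phenoxide → debenzylation.
6. Stereochemistry: C3 from the oxazolidinone auxiliary; C1 by aryl addition anti to the C3 arm on the E alkene; C2 by kinetic protonation anti to the same arm; the ring closure forms no stereocenter.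

Key step: step 10

Assumption: the target is drawn as the free hydrogen sulfate; sulfate half-esters are carried as tetrabutylammonium salts and the acid is released in the last step.

**Route**

Step 1
Reactants: 1 4-(tert-butoxy)-4-oxobutanoic acid; 2 (4S)-4-benzyl-1,3-oxazolidin-2-one
Product: 4 tert-butyl 4-[(4S)-4-benzyl-2-oxo-1,3-oxazolidin-3-yl]-4-oxobutanoate, via mixed pivalic anhydride 3 (not isolated)
Conditions: tBuCOCl, Et3N, THF, −20 °C; then 2, LiCl, −20 °C → rt
Reagents that add atoms: none
Why: N-acylation of the Evans oxazolidinone by the mixed pivalic anhydride (Et3N/LiCl) is the standard route to such imides and creates no stereocenter.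

Step 2
Reactants: 4 tert-butyl 4-[(4S)-4-benzyl-2-oxo-1,3-oxazolidin-3-yl]-4-oxobutanoate
Product: 5 tert-butyl (3R)-3-[(benzyloxy)methyl]-4-[(4S)-4-benzyl-2-oxo-1,3-oxazolidin-3-yl]-4-oxobutanoate
Conditions: TiCl4, iPr2NEt, CH2Cl2, 0 °C; then BnOCH2Cl, 0 °C
Reagents that add atoms: benzyl chloromethyl ether ClCOCc1ccccc1
Why: Evans alkylation: the chelated Z-titanium enolate forms only at the more acidic imide α-CH2 and takes the chloromethyl ether on the face away from the benzyl group of the auxiliary, which sets C3 of the target (R in 5).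

Step 3
Reactants: 5 tert-butyl (3R)-3-[(benzyloxy)methyl]-4-[(4S)-4-benzyl-2-oxo-1,3-oxazolidin-3-yl]-4-oxobutanoate
Product: 7 (4R)-4-[(benzyloxy)methyl]oxolan-2-one, via hydroxy ester 6 (not isolated)
Conditions: LiBH4, THF, H2O (1 equiv), 0 °C; then CF3CO2H, CH2Cl2, rt
Reagents that add atoms: none
Why: LiBH4 cleaves the imide reductively to the primary alcohol while the tert-butyl ester survives, and acid then closes the γ-lactone with loss of isobutene (lactonization), leaving the stereocenter untouched.

Step 4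
Reactants: 8 3-hydroxy-4-methoxybenzaldehyde (isovanillin)
Product: 9 4-methoxy-3-[(triisopropylsilyl)oxy]benzaldehyde
Conditions: iPr3SiCl, imidazole, DMF, rt
Reagents that add atoms: chlorotri(propan-2-yl)silane CC(C)[Si](Cl)(C(C)C)C(C)C
Why: Silylation of the phenol gives an aryl silyl ether that withstands amide base, Grignard reagent and borohydride and falls to fluoride alone, which is what the ring closure needs.

Step 5
Reactants: 7 (4R)-4-[(benzyloxy)methyl]oxolan-2-one; 9 4-methoxy-3-[(triisopropylsilyl)oxy]benzaldehyde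
Product: 10 (3R,4R)-4-[(benzyloxy)methyl]-3-{hydroxy[4-methoxy-3-(triisopropylsilyloxy)phenyl]methyl}oxolan-2-one (3,4-trans; both carbinol epimers)
Conditions: LiN(iPr)2, THF, −78 °C; then 9, −78 °C; aq. NH4Cl
Reagents that add atoms: none
Why: Aldol addition of the lactone lithium enolate to a non-enolizable aldehyde occurs anti to the ring substituent; the two new centers (ring carbon and carbinol) disappear again in step 6, so their ratio does not matter.

Step 6
Reactants: 10 (3R,4R)-4-[(benzyloxy)methyl]-3-{hydroxy[4-methoxy-3-(triisopropylsilyloxy)phenyl]methyl}oxolan-2-one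
Product: 12 (3E,4R)-4-[(benzyloxy)methyl]-3-{[4-methoxy-3-(triisopropylsilyloxy)phenyl]methylidene}oxolan-2-one, via mesylate 11 (not isolated)
Conditions: MeSO2Cl, Et3N, CH2Cl2, 0 °C; then DBU, 0 °C → rt, short contact
Reagents that add atoms: none
Why: Mesylation followed by E1cB elimination gives the conjugated (E)-arylidene lactone, the thermodynamically preferred isomer with the aryl group away from the carbonyl, and short exposure to base keeps the γ-hydrogen at the stereocenter in place.

Step 7
Reactants: 12 (3E,4R)-4-[(benzyloxy)methyl]-3-{[4-methoxy-3-(triisopropylsilyloxy)phenyl]methylidene}oxolan-2-one; 13 1-(benzyloxy)-4-bromo-2-methoxybenzene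
Product: 16 (3R,4R)-3-{(S)-[4-(benzyloxy)-3-methoxyphenyl][4-methoxy-3-(triisopropylsilyloxy)phenyl]methyl}-4-[(benzyloxy)methyl]oxolan-2-one (3,4-cis), via arylmagnesium bromide 14 (not isolated), via silyl ketene acetal 15 (not isolated)
Conditions: 13, Mg, THF, 40 °C; then CuBr·SMe2 (10 mol %), Me3SiCl, 12, THF, −78 → −30 °C; then AcOH, THF, −78 °C
Reagents that add atoms: none
Why: Copper-catalyzed conjugate addition of an aryl Grignard reagent (Me3SiCl-accelerated) to the exocyclic enoate puts the aryl group on C1 from the alkene face anti to the pseudoaxial benzyloxymethyl group on C3, which with the E geometry fixes C1 (S), and kinetic protonation of the silyl ketene acetal from the same open face places the C2 hydrogen anti to that group and so gives the cis lactone (C2 R).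

Step 8
Reactants: 16 (3R,4R)-3-{(S)-[4-(benzyloxy)-3-methoxyphenyl][4-methoxy-3-(triisopropylsilyloxy)phenyl]methyl}-4-[(benzyloxy)methyl]oxolan-2-one
Product: 17 (2R,3S)-2-{(S)-[4-(benzyloxy)-3-methoxyphenyl][4-methoxy-3-(triisopropylsilyloxy)phenyl]methyl}-3-[(benzyloxy)methyl]butane-1,4-diol
Conditions: LiBH4, THF, 0 °C → rt
Reagents that add atoms: none
Why: Lactone to 1,4-diol reduction with LiBH4, a reagent too weakly basic to epimerize the α-carbon before the carbonyl is consumed and inert to the silyl and benzyl ethers.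

Step 9
Reactants: 17 (2R,3S)-2-{(S)-[4-(benzyloxy)-3-methoxyphenyl][4-methoxy-3-(triisopropylsilyloxy)phenyl]methyl}-3-[(benzyloxy)methyl]butane-1,4-diol
Product: 19 (5R,6R)-5-{(S)-[4-(benzyloxy)-3-methoxyphenyl][4-methoxy-3-(triisopropylsilyloxy)phenyl]methyl}-6-[(benzyloxy)methyl]-1,3,2-dioxathiepane 2,2-dioxide, via cyclic sulfite 18 (not isolated)
Conditions: SOCl2, Et3N, CH2Cl2 (0.01 M), 0 °C; then RuCl3·3H2O (1 mol %), NaIO4, MeCN/H2O, 0 °C, 10 min
Reagents that add atoms: thionyl chloride O=S(Cl)Cl; sodium periodate [Na+].[O-]I(=O)(=O)=O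
Why: Two-stage cyclic sulfate synthesis (cyclic sulfite from SOCl2, then RuO4-catalyzed oxidation at sulfur), which is established for 1,4-diols as for 1,2- and 1,3-diols; the cis substituents favour the seven-membered ring and no stereocenter is touched.

Step 10
Reactants: 19 (5R,6R)-5-{(S)-[4-(benzyloxy)-3-methoxyphenyl][4-methoxy-3-(triisopropylsilyloxy)phenyl]methyl}-6-[(benzyloxy)methyl]-1,3,2-dioxathiepane 2,2-dioxide
Product: 22 tetrabutylammonium [(1S,2R,3R)-1-[4-(benzyloxy)-3-methoxyphenyl]-3-[(benzyloxy)methyl]-7-hydroxy-6-methoxy-1,2,3,4-tetrahydronaphthalen-2-yl]methyl sulfate, via tetrabutylammonium phenoxide 20 (not isolated), via cyclohexadienone 21 (not isolated)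
Conditions: Bu4NF (1.0 M in THF, 1.05 equiv), THF (0.003 M), −20 °C; then 45 °C
Reagents that add atoms: tetrabutylammonium fluoride CCCC[N+](CCCC)(CCCC)CCCC.[F-]
Why: Proposed new method: fluoride removes the silyl group and leaves a tetrabutylammonium phenoxide whose carbon para to O− (the future C4a) attacks the primary C4–O carbon of the cyclic sulfate in an intramolecular SN2 displacement; the dienone tautomerizes to the phenol and the sulfur stays on the other oxygen as the monoester anion, which is inert to a second displacement. The closest known reactions are the Ar2-6 closure of 4-arylbutyl sulfonates to tetralins by an electron-rich arene or phenoxide, and the single SN2 opening of cyclic sulfates (seven-membered ones included) by carbon nucleophiles. Ring B closes 6-exo-tet. No stereocenter is formed (C4 is a CH2 group, C4a returns to sp2), and C1, C2 and C3 carry no hydrogen that is acidic under these conditions, so they are untouched. The selectivities needed are: C- over O-alkylation (the oxygen cannot reach either CH2 within the molecule, and high dilution holds back the bimolecular path); para (C4a) over ortho (C8, flanked by O− and C1); six- over five-membered closure (attack on the CH2O carbon of the C2 arm would be an Ar2-5 closure, in which the π face of the arene cannot be reached, and that carbon is shielded by the diarylmethyl group); and ring A over the benzyl-protected ring (a neutral aryl ether does not displace an alkyl sulfate at this temperature). Fluoride is added cold in one equivalent, so it is consumed at silicon before it can open the sulfate.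

Step 11
Reactants: 22 tetrabutylammonium [(1S,2R,3R)-1-[4-(benzyloxy)-3-methoxyphenyl]-3-[(benzyloxy)methyl]-7-hydroxy-6-methoxy-1,2,3,4-tetrahydronaphthalen-2-yl]methyl sulfate
Product: 23 [(1S,2R,3R)-7-hydroxy-1-(4-hydroxy-3-methoxyphenyl)-3-(hydroxymethyl)-6-methoxy-1,2,3,4-tetrahydronaphthalen-2-yl]methyl hydrogen sulfate
Conditions: H2 (1 atm), Pd/C, MeOH, rt; then HCl (1.0 equiv), H2O, 0 °C, reversed-phase chromatography
Reagents that add atoms: none
Why: Hydrogenolysis over Pd/C removes the aryl and the alkyl benzyl ether while the sulfate monoester anion and the ring C–C bonds at the benzylic carbons stay intact, and one equivalent of acid then releases the hydrogen sulfate.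

**Compound list**

1 | 4-(tert-butoxy)-4-oxobutanoic acid (mono-tert-butyl succinate) | CC(C)(C)OC(=O)CCC(=O)O | starting material
2 | (4S)-4-benzyl-1,3-oxazolidin-2-one | O=C1N[C@@H](Cc2ccccc2)CO1 | starting material
3 | 4-(tert-butoxy)-4-oxobutanoic 2,2-dimethylpropanoic anhydride | CC(C)(C)OC(=O)CCC(=O)OC(=O)C(C)(C)C | intermediate
4 | tert-butyl 4-[(4S)-4-benzyl-2-oxo-1,3-oxazolidin-3-yl]-4-oxobutanoate | CC(C)(C)OC(=O)CCC(=O)N1[C@@H](Cc2ccccc2)COC1=O | intermediate
5 | tert-butyl (3R)-3-[(benzyloxy)methyl]-4-[(4S)-4-benzyl-2-oxo-1,3-oxazolidin-3-yl]-4-oxobutanoate | CC(C)(C)OC(=O)C[C@H](COCc1ccccc1)C(=O)N1[C@@H](Cc2ccccc2)COC1=O | intermediate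
6 | tert-butyl (3S)-3-[(benzyloxy)methyl]-4-hydroxybutanoate | CC(C)(C)OC(=O)C[C@H](COCc1ccccc1)CO | intermediate
7 | (4R)-4-[(benzyloxy)methyl]oxolan-2-one | O=C1C[C@H](COCc2ccccc2)CO1 | intermediate
8 | 3-hydroxy-4-methoxybenzaldehyde (isovanillin) | COc1ccc(C=O)cc1O | starting material
9 | 4-methoxy-3-[(triisopropylsilyl)oxy]benzaldehyde | COc1ccc(C=O)cc1O[Si](C(C)C)(C(C)C)C(C)C | intermediate
10 | (3R,4R)-4-[(benzyloxy)methyl]-3-{hydroxy[4-methoxy-3-(triisopropylsilyloxy)phenyl]methyl}oxolan-2-one (3,4-trans; both carbinol epimers) | O=C1OC[C@@H](COCc2ccccc2)[C@@H]1C(O)c1ccc(OC)c(O[Si](C(C)C)(C(C)C)C(C)C)c1 | intermediate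
11 | [(3R,4R)-4-[(benzyloxy)methyl]-2-oxooxolan-3-yl][4-methoxy-3-(triisopropylsilyloxy)phenyl]methyl methanesulfonate (both epimers at the sulfonate carbon) | O=C1OC[C@@H](COCc2ccccc2)[C@@H]1C(OS(C)(=O)=O)c1ccc(OC)c(O[Si](C(C)C)(C(C)C)C(C)C)c1 | intermediate
12 | (3E,4R)-4-[(benzyloxy)methyl]-3-{[4-methoxy-3-(triisopropylsilyloxy)phenyl]methylidene}oxolan-2-one | COc1ccc(/C=C2\[C@H](COCc3ccccc3)COC2=O)cc1O[Si](C(C)C)(C(C)C)C(C)C | intermediate
13 | 1-(benzyloxy)-4-bromo-2-methoxybenzene | COc1cc(Br)ccc1OCc1ccccc1 | starting material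
14 | [4-(benzyloxy)-3-methoxyphenyl]magnesium bromide | COc1cc([Mg]Br)ccc1OCc1ccccc1 | intermediate
15 | {[(4R)-3-{(S)-[4-(benzyloxy)-3-methoxyphenyl][4-methoxy-3-(triisopropylsilyloxy)phenyl]methyl}-4-[(benzyloxy)methyl]-4,5-dihydrofuran-2-yl]oxy}trimethylsilane | C[Si](C)(C)OC1=C([C@@H](c2ccc(OCc3ccccc3)c(OC)c2)c2ccc(OC)c(O[Si](C(C)C)(C(C)C)C(C)C)c2)[C@H](COCc2ccccc2)CO1 | intermediate
16 | (3R,4R)-3-{(S)-[4-(benzyloxy)-3-methoxyphenyl][4-methoxy-3-(triisopropylsilyloxy)phenyl]methyl}-4-[(benzyloxy)methyl]oxolan-2-one (3,4-cis) | O=C1OC[C@@H](COCc2ccccc2)[C@H]1[C@@H](c1ccc(OCc2ccccc2)c(OC)c1)c1ccc(OC)c(O[Si](C(C)C)(C(C)C)C(C)C)c1 | intermediate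
17 | (2R,3S)-2-{(S)-[4-(benzyloxy)-3-methoxyphenyl][4-methoxy-3-(triisopropylsilyloxy)phenyl]methyl}-3-[(benzyloxy)methyl]butane-1,4-diol | COc1cc(ccc1OCc1ccccc1)[C@H]([C@@H](CO)[C@H](COCc1ccccc1)CO)c1ccc(OC)c(O[Si](C(C)C)(C(C)C)C(C)C)c1 | intermediate
18 | (5R,6R)-5-{(S)-[4-(benzyloxy)-3-methoxyphenyl][4-methoxy-3-(triisopropylsilyloxy)phenyl]methyl}-6-[(benzyloxy)methyl]-1,3,2-dioxathiepane 2-oxide (either configuration at sulfur) | COc1cc(ccc1OCc1ccccc1)[C@H]([C@H]1COS(=O)OC[C@H]1COCc1ccccc1)c1ccc(OC)c(O[Si](C(C)C)(C(C)C)C(C)C)c1 | intermediate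
19 | (5R,6R)-5-{(S)-[4-(benzyloxy)-3-methoxyphenyl][4-methoxy-3-(triisopropylsilyloxy)phenyl]methyl}-6-[(benzyloxy)methyl]-1,3,2-dioxathiepane 2,2-dioxide | COc1cc(ccc1OCc1ccccc1)[C@H]([C@H]1COS(=O)(=O)OC[C@H]1COCc1ccccc1)c1ccc(OC)c(O[Si](C(C)C)(C(C)C)C(C)C)c1 | intermediate
20 | tetrabutylammonium 5-{(R)-[4-(benzyloxy)-3-methoxyphenyl][(5R,6R)-6-[(benzyloxy)methyl]-2,2-dioxo-1,3,2-dioxathiepan-5-yl]methyl}-2-methoxyphenolate (same spatial arrangement as 19; the descriptor of the methine carbon changes by the sequence rule) | COc1cc(ccc1OCc1ccccc1)[C@H]([C@H]1COS(=O)(=O)OC[C@H]1COCc1ccccc1)c1ccc(OC)c([O-])c1.CCCC[N+](CCCC)(CCCC)CCCC | intermediate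
21 | tetrabutylammonium [(1S,2R,3R)-1-[4-(benzyloxy)-3-methoxyphenyl]-3-[(benzyloxy)methyl]-6-methoxy-7-oxo-1,2,3,4,4a,7-hexahydronaphthalen-2-yl]methyl sulfate (either configuration at C4a) | COc1cc(ccc1OCc1ccccc1)[C@@H]1[C@@H](COS(=O)(=O)[O-])[C@H](COCc3ccccc3)CC2C=C(OC)C(=O)C=C12.CCCC[N+](CCCC)(CCCC)CCCC | intermediate
22 | tetrabutylammonium [(1S,2R,3R)-1-[4-(benzyloxy)-3-methoxyphenyl]-3-[(benzyloxy)methyl]-7-hydroxy-6-methoxy-1,2,3,4-tetrahydronaphthalen-2-yl]methyl sulfate | COc1cc(ccc1OCc1ccccc1)[C@@H]1[C@@H](COS(=O)(=O)[O-])[C@H](COCc3ccccc3)Cc2cc(OC)c(O)cc12.CCCC[N+](CCCC)(CCCC)CCCC | intermediate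
23 | [(1S,2R,3R)-7-hydroxy-1-(4-hydroxy-3-methoxyphenyl)-3-(hydroxymethyl)-6-methoxy-1,2,3,4-tetrahydronaphthalen-2-yl]methyl hydrogen sulfate | COc1cc([C@H]2c3cc(O)c(OC)cc3C[C@@H](CO)[C@@H]2COS(=O)(=O)O)ccc1O | target

**Count and risks**

Total steps: 11. Longest linear sequence: 10 steps (steps 1–3 and 5–11; step 4 is a one-step branch).

Steps most likely to fail:

1. Step 10. The seven-membered ring holds the CH2O carbon of the C2 arm gauche to C4, so closure has to pass through a conformer with the C2 and C3 arms axial. If that slows the C-alkylation, bimolecular O-alkylation or opening of the sulfate by fluoride may take over. The fallback uses known chemistry and sets out from 19. Tetrabutylammonium iodide in acetone should open the cyclic sulfate by SN2 at the less hindered CH2 (C4; the other CH2 sits next to the carbon that bears the diarylmethyl group), giving tetrabutylammonium (2R,3R)-2-{(S)-[4-(benzyloxy)-3-methoxyphenyl][4-methoxy-3-(triisopropylsilyloxy)phenyl]methyl}-3-[(benzyloxy)methyl]-4-iodobutyl sulfate F1. Bu4NF in dilute THF should then free the phenoxide, which closes ring B on the open-chain primary iodide by the ordinary Ar2-6 phenoxide alkylation through an unconstrained chair. The fallback comes back to the route at 22.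

2. Step 7. Aryl transfer to the electron-rich β-aryl enoate may be slow, so that 1,2-addition to the lactone competes; facial control at C1 may be incomplete; or the kinetic protonation may drift toward the trans lactone.

3. Step 9. RuO4 may oxidize the two electron-rich rings or the benzylic ether CH2 groups before the sulfite is consumed, or oligomeric sulfites may form in place of the seven-membered ring. The fallback avoids any oxidant and sets out from 17. The dialkoxide (NaH, THF, high dilution) should take the sulfuryl group directly from 1,1'-sulfonyldiimidazole (O=S(=O)(n1ccnc1)n1ccnc1). It comes back to the route at 19, and no new compound arises (F0).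

**Further compounds**

F1 | step 10 | tetrabutylammonium (2R,3R)-2-{(S)-[4-(benzyloxy)-3-methoxyphenyl][4-methoxy-3-(triisopropylsilyloxy)phenyl]methyl}-3-[(benzyloxy)methyl]-4-iodobutyl sulfate | COc1cc(ccc1OCc1ccccc1)[C@H]([C@@H](COS(=O)(=O)[O-])[C@H](COCc1ccccc1)CI)c1ccc(OC)c(O[Si](C(C)C)(C(C)C)C(C)C)c1.CCCC[N+](CCCC)(CCCC)CCCC
F0 | step 9 | none | none
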